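**Retrosynthetic overview**

1. Ring C is closed last: the O1–C2 bond is made by Mitsunobu etherification of a ring-opened triol, and the two MOM ethers on ring B are then removed.
2. The strategy rests on this feature: C6, C7 with its oxygen, C8 and the whole C8 prenyl chain are the intact skeleton of 6-methylhept-5-en-2-one, and C8a–C4a–C4–C3–C2–O1 is a δ-lactone that carries C5 as an exocyclic methoxymethylene carbon. A [3+3] Michael–Claisen aromatisation forms C5–C6 and C8–C8a and gives ring A with the 7-OH/8-prenyl pattern already in place.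
3. The lactone comes from an Evans allylation of the ring B arylacetyl imide (sets C3), LiBH4 cleavage, selective hydroboration, oxidative lactonisation and formylation/O-methylation.
4. Ring B comes from resorcinol by two directed ortho-metalations (prenyl bromide, then ethylene oxide).
5. Order of rings: ring B (from resorcinol), the temporary lactone ring, ring A, ring C.

Key step: step 11

Remark: the stereodescriptor in the given SMILES corresponds to (3S), and every intermediate is drawn in that series. Ar stands for 2,4-bis(methoxymethoxy)-3-(3-methylbut-2-en-1-yl)phenyl (protected ring B), and atom numbers C2 to C8a and O1 are those of the chroman of the target.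

**Route**

Step 1
Reactants: 1 resorcinol
Product: 2 1,3-bis(methoxymethoxy)benzene
Conditions: MOMCl, i-Pr2NEt, CH2Cl2, 0 °C to rt
Reagents that add atoms: chloromethyl methyl ether, COCCl
Why: Both phenols are O-alkylated by the reactive α-chloro ether under amine base (MOM protection), which gives two base-stable ortho-directing groups.

Step 2
Reactants: 2 1,3-bis(methoxymethoxy)benzene; 3 prenyl bromide
Product: 5 1,3-bis(methoxymethoxy)-2-(3-methylbut-2-en-1-yl)benzene, via 2-lithio-1,3-bis(methoxymethoxy)benzene 4 (not isolated)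
Conditions: n-BuLi, THF, 0 °C; then CuBr·SMe2 (10 mol %), 3, −78 °C to rt
Reagents that add atoms: none
Why: Directed ortho-metalation takes the proton between the two OMOM groups, and copper-assisted SN2 alkylation of the aryllithium with the allylic bromide should give the linear prenyl arene.

Step 3
Reactants: 5 1,3-bis(methoxymethoxy)-2-(3-methylbut-2-en-1-yl)benzene; 6 ethylene oxide
Product: 8 2-Ar-ethan-1-ol, via aryllithium 7 (not isolated)
Conditions: n-BuLi, TMEDA, THF, −20 to 0 °C; then 6, −78 °C to rt; H2O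
Reagents that add atoms: none
Why: A second directed ortho-metalation occurs next to an OMOM group (the two open ortho sites are equivalent by symmetry), and the aryllithium opens the epoxide to the 2-arylethanol.

Step 4
Reactants: 8 2-Ar-ethan-1-ol
Product: 9 Ar-acetic acid
Conditions: TEMPO (20 mol %), PhI(OAc)2 (2.2 equiv), MeCN/H2O 1:1, rt
Reagents that add atoms: water, O
Why: Oxoammonium oxidation of the primary alcohol in aqueous medium proceeds through the aldehyde hydrate to the carboxylic acid and leaves trisubstituted alkenes and MOM acetals untouched.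

Step 5
Reactants: 9 Ar-acetic acid; 10 (S)-4-benzyl-1,3-oxazolidin-2-one
Product: 12 (4S)-4-benzyl-3-(Ar-acetyl)-1,3-oxazolidin-2-one, via mixed pivalic anhydride 11 (not isolated)
Conditions: PivCl, Et3N, THF, −20 °C; then 10, LiCl, rt
Reagents that add atoms: none
Why: N-acylation of the oxazolidinone through the mixed anhydride (LiCl/Et3N activation) attaches the auxiliary under mild, non-acidic conditions.

Step 6
Reactants: 12 (4S)-4-benzyl-3-(Ar-acetyl)-1,3-oxazolidin-2-one; 13 allyl bromide
Product: 15 (4S)-4-benzyl-3-[(2S)-2-Ar-pent-4-enoyl]-1,3-oxazolidin-2-one, via sodium Z-enolate 14 (not isolated)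
Conditions: NaHMDS, THF, −78 °C; then 13, −78 to −40 °C; aq NH4Cl
Reagents that add atoms: none
Why: Evans asymmetric alkylation: the chelated Z-enolate is allylated on the face opposite the benzyl group of the (S)-auxiliary, which sets C3 as (S) because the aryl group outranks allyl.

Step 7
Reactants: 15 (4S)-4-benzyl-3-[(2S)-2-Ar-pent-4-enoyl]-1,3-oxazolidin-2-one
Product: 16 (2S)-2-Ar-pent-4-en-1-ol
Conditions: LiBH4, MeOH (1 equiv), THF, 0 °C to rt
Reagents that add atoms: none
Why: Hydride reduction of the exocyclic imide carbonyl cleaves the auxiliary and gives the primary alcohol, after which C3 is no longer α to a carbonyl and cannot epimerise.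

Step 8
Reactants: 16 (2S)-2-Ar-pent-4-en-1-ol
Product: 18 (2S)-2-Ar-pentane-1,5-diol, via bis(9-borabicyclononyl) adduct 17 (not isolated)
Conditions: 9-BBN (2.2 equiv), THF, 0 °C to rt; then NaOH, H2O2, 0 °C to rt
Reagents that add atoms: hydrogen peroxide, OO
Why: Anti-Markovnikov hydroboration–oxidation with the bulky borane should take only the monosubstituted alkene and spare the trisubstituted prenyl double bond.

Step 9
Reactants: 18 (2S)-2-Ar-pentane-1,5-diol
Product: 20 (5S)-5-Ar-oxan-2-one, via lactol 19 (not isolated)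
Conditions: Cu(MeCN)4OTf (5 mol %), 2,2'-bipyridine (5 mol %), TEMPO (5 mol %), N-methylimidazole (10 mol %), air, MeCN, rt
Reagents that add atoms: none
Why: Copper/nitroxyl aerobic oxidative lactonisation should oxidise the unbranched C5 carbinol in preference to the β-branched C1 carbinol, and the lactol that forms is oxidised on to the δ-lactone.

Step 10
Reactants: 20 (5S)-5-Ar-oxan-2-one; 21 ethyl formate
Product: 23 (3E,5S)-5-Ar-3-(methoxymethylidene)oxan-2-one, via sodium formyl enolate 22 (not isolated)
Conditions: NaH, 21, THF (cat. EtOH), 0 °C to rt; then Me2SO4, DMF, 0 °C to rt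
Reagents that add atoms: dimethyl sulfate, COS(=O)(=O)OC
Why: Claisen formylation at the only α-position, then O-methylation of the stabilised enolate by the hard sulfate electrophile, should give the β-methoxy enoate, mainly as the E isomer, whose geometry is not critical later.

Step 11
Reactants: 23 (3E,5S)-5-Ar-3-(methoxymethylidene)oxan-2-one; 24 6-methylhept-5-en-2-one
Product: 28 4-[(2S)-2-Ar-3-hydroxypropyl]-2-(3-methylbut-2-en-1-yl)benzene-1,3-diol, via lithium enolate 25 (not isolated), via lithium dienolate 26 (not isolated), via cyclohexenedione 27 (not isolated)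
Conditions: 24 (2.2 equiv), LDA (2.1 equiv), THF, −78 °C; then 23, DMPU, −78 to 0 °C; then KOt-Bu (3 equiv), 0 to 50 °C; AcOH, H2O
Reagents that add atoms: none
Why: Proposed new method: the kinetic methyl-side enolate 25 adds to C5 of the s-cis-locked β-methoxy enoate and methoxide leaves (addition–elimination), which forms C5–C6; the doubly activated C6–H is then removed by the second equivalent of enolate to give dienolate 26, whose delocalisation lets the C4a=C5 geometry equilibrate. Under KOt-Bu the C8 enolate attacks the lactone carbonyl C8a in a 6-(enolendo)-exo-trig Claisen closure that expels the C2 alkoxide, and cyclohexenedione 27 tautomerises to the resorcinolate, so ring A forms without an oxidant. The closest known reactions are the consecutive Michael–Claisen synthesis of cyclohexane-1,3-diones from ketones and acrylates, Michael–Dieckmann resorcinol syntheses from acetonedicarboxylates and alkynyl carbonyl compounds, and the biomimetic Claisen aromatisation of poly-β-carbonyl chains. No stereocentre is formed, and C3 is not acidic in any intermediate, so it is carried through unchanged. The step needs the prenyl chain at C8 and not at C6, which rests on kinetic deprotonation of the methyl group at −78 °C and on the fact that, once C5–C6 exists, only C8 can reach C8a through a six-membered transition state. It also needs C- over O-acylation, which is expected because O-acylation to an α-pyrone is reversible in the aprotic basic medium (the expelled alkoxide can re-add) whereas C-acylation is made irreversible by aromatisation.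

Step 12
Reactants: 28 4-[(2S)-2-Ar-3-hydroxypropyl]-2-(3-methylbut-2-en-1-yl)benzene-1,3-diol
Product: 29 (3S)-3-Ar-8-(3-methylbut-2-en-1-yl)-3,4-dihydro-2H-chromen-7-ol
Conditions: PPh3, DIAD, THF (0.02 M), 0 °C to rt
Reagents that add atoms: none
Why: Intramolecular Mitsunobu etherification (6-exo-tet) of the activated primary alcohol by the C8a phenol, the only phenol that can reach C2, closes ring C without touching C3.

Step 13
Reactants: 29 (3S)-3-Ar-8-(3-methylbut-2-en-1-yl)-3,4-dihydro-2H-chromen-7-ol
Product: 30 (3S)-3-[2,4-dihydroxy-3-(3-methylbut-2-en-1-yl)phenyl]-8-(3-methylbut-2-en-1-yl)-3,4-dihydro-2H-chromen-7-ol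
Conditions: HCl (1 M) in MeOH, rt
Reagents that add atoms: none
Why: Acid-catalysed acetal methanolysis removes both aryl MOM ethers, and dilute acid at room temperature should leave the prenyl groups and C3 intact.

**Compound list**

1 | resorcinol | Oc1cccc(O)c1 | starting material
2 | 1,3-bis(methoxymethoxy)benzene | COCOc1cccc(OCOC)c1 | intermediate
3 | prenyl bromide (1-bromo-3-methylbut-2-ene) | CC(C)=CCBr | starting material
4 | 2-lithio-1,3-bis(methoxymethoxy)benzene (not isolated) | [Li]c1c(OCOC)cccc1OCOC | intermediate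
5 | 1,3-bis(methoxymethoxy)-2-(3-methylbut-2-en-1-yl)benzene | COCOc1cccc(OCOC)c1CC=C(C)C | intermediate
6 | ethylene oxide | C1CO1 | starting material
7 | [2,4-bis(methoxymethoxy)-3-(3-methylbut-2-en-1-yl)phenyl]lithium (not isolated) | [Li]c1ccc(OCOC)c(CC=C(C)C)c1OCOC | intermediate
8 | 2-[2,4-bis(methoxymethoxy)-3-(3-methylbut-2-en-1-yl)phenyl]ethan-1-ol | CC(C)=CCc1c(OCOC)ccc(CCO)c1OCOC | intermediate
9 | [2,4-bis(methoxymethoxy)-3-(3-methylbut-2-en-1-yl)phenyl]acetic acid | CC(C)=CCc1c(OCOC)ccc(CC(=O)O)c1OCOC | intermediate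
10 | (S)-4-benzyl-1,3-oxazolidin-2-one | O=C1N[C@@H](Cc2ccccc2)CO1 | starting material
11 | Ar-acetic pivalic anhydride (not isolated) | CC(C)=CCc1c(OCOC)ccc(CC(=O)OC(=O)C(C)(C)C)c1OCOC | intermediate
12 | (4S)-4-benzyl-3-(Ar-acetyl)-1,3-oxazolidin-2-one | CC(C)=CCc1c(OCOC)ccc(CC(=O)N2C(=O)OC[C@@H]2Cc2ccccc2)c1OCOC | intermediate
13 | allyl bromide | C=CCBr | starting material
14 | sodium Z-enolate of 12 (not isolated) | CC(C)=CCc1c(OCOC)ccc(/C=C(\[O-])N2C(=O)OC[C@@H]2Cc2ccccc2)c1OCOC.[Na+] | intermediate
15 | (4S)-4-benzyl-3-[(2S)-2-Ar-pent-4-enoyl]-1,3-oxazolidin-2-one | CC(C)=CCc1c(OCOC)ccc([C@H](CC=C)C(=O)N2C(=O)OC[C@@H]2Cc2ccccc2)c1OCOC | intermediate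
16 | (2S)-2-Ar-pent-4-en-1-ol | CC(C)=CCc1c(OCOC)ccc([C@H](CC=C)CO)c1OCOC | intermediate
17 | O,C-bis(9-borabicyclo[3.3.1]nonan-9-yl) adduct of 16 (not isolated) | CC(C)=CCc1c(OCOC)ccc([C@H](CCCB2C3CCCC2CCC3)COB2C3CCCC2CCC3)c1OCOC | intermediate
18 | (2S)-2-Ar-pentane-1,5-diol | CC(C)=CCc1c(OCOC)ccc([C@H](CCCO)CO)c1OCOC | intermediate
19 | (5S)-5-Ar-oxan-2-ol, both anomers (not isolated) | CC(C)=CCc1c(OCOC)ccc([C@H]2COC(O)CC2)c1OCOC | intermediate
20 | (5S)-5-Ar-oxan-2-one | CC(C)=CCc1c(OCOC)ccc([C@H]2COC(=O)CC2)c1OCOC | intermediate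
21 | ethyl formate | CCOC=O | starting material
22 | sodium enolate of (5S)-5-Ar-3-formyloxan-2-one (not isolated) | CC(C)=CCc1c(OCOC)ccc([C@H]2COC(=O)C(=C[O-])C2)c1OCOC.[Na+] | intermediate
23 | (3E,5S)-5-Ar-3-(methoxymethylidene)oxan-2-one | CC(C)=CCc1c(OCOC)ccc([C@H]2COC(=O)/C(=C/OC)C2)c1OCOC | intermediate
24 | 6-methylhept-5-en-2-one | CC(=O)CCC=C(C)C | starting material
25 | lithium 6-methylhepta-1,5-dien-2-olate (not isolated) | C=C(O[Li])CCC=C(C)C | intermediate
26 | lithium dienolate of (5S)-5-Ar-3-(7-methyl-3-oxooct-6-en-1-ylidene)oxan-2-one (not isolated) | CC(C)=CCc1c(OCOC)ccc([C@H]2COC(=O)C(=CC=C([O-])CCC=C(C)C)C2)c1OCOC.[Li+] | intermediate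
27 | potassium alkoxide of 4-[(2S)-2-Ar-3-hydroxypropyl]-2-(3-methylbut-2-en-1-yl)cyclohex-4-ene-1,3-dione (not isolated) | CC(C)=CCc1c(OCOC)ccc([C@H](CC2=CCC(=O)C(CC=C(C)C)C2=O)C[O-])c1OCOC.[K+] | intermediate
28 | 4-[(2S)-2-Ar-3-hydroxypropyl]-2-(3-methylbut-2-en-1-yl)benzene-1,3-diol | CC(C)=CCc1c(OCOC)ccc([C@H](Cc2ccc(O)c(CC=C(C)C)c2O)CO)c1OCOC | intermediate
29 | (3S)-3-Ar-8-(3-methylbut-2-en-1-yl)-3,4-dihydro-2H-chromen-7-ol | CC(C)=CCc1c(OCOC)ccc([C@H]2COc3c(ccc(O)c3CC=C(C)C)C2)c1OCOC | intermediate
30 | (3S)-3-[2,4-dihydroxy-3-(3-methylbut-2-en-1-yl)phenyl]-8-(3-methylbut-2-en-1-yl)-3,4-dihydro-2H-chromen-7-ol | CC(C)=CCc1c(O)ccc([C@H]2COc3c(ccc(O)c3CC=C(C)C)C2)c1O | target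

**Step count**

Total: 13 steps. Longest linear sequence: 13 steps (resorcinol to 30).

**Steps most likely to fail**

1. Step 11 (key step). The addition–elimination at the push–pull enoate may be slow, so that attack on the lactone carbonyl or proton exchange that scrambles the ketone enolate competes; the dienolate may also be diverted by O-acylation to an α-pyrone. The fallback abandons the annulation and builds the C4–C4a bond by a second Evans alkylation; it sets out from 5 and 12 and comes back at 28. Compound 5 is lithiated as in step 3 and aryllithium 7 is quenched with DMF to give 2,4-bis(methoxymethoxy)-3-(3-methylbut-2-en-1-yl)benzaldehyde F1. HCl in MeOH at room temperature gives 2,4-dihydroxy-3-(3-methylbut-2-en-1-yl)benzaldehyde F2, and allyl bromide 13 with K2CO3 in DMF gives 2,4-bis(allyloxy)-3-(3-methylbut-2-en-1-yl)benzaldehyde F3. NaBH4 in MeOH gives the benzyl alcohol F4, and MsCl, Et3N and LiCl give the benzyl chloride F5. The sodium enolate 14 of imide 12 is alkylated with F5 (Bu4NI, THF, −78 to −20 °C), with the same facial sense as in step 6, to give the benzylated imide F6. LiBH4 gives the primary alcohol F7, and Pd(PPh3)4 with morpholine in THF removes both allyl ethers to give 28.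

2. Step 9. Oxidation may start at the branched C1 carbinol and lead to the regioisomeric 3-aryl lactone. The fallback fixes the regiochemistry by differentiating the two ends before oxidation; it sets out from 16 and comes back at 20. TBSCl and imidazole give the silyl ether F8, 9-BBN followed by NaOH/H2O2 gives the primary alcohol F9, and TEMPO/PhI(OAc)2 in MeCN/H2O gives the carboxylic acid F10. TBAF in THF gives the hydroxy acid F11, which is closed with EDC·HCl and DMAP to 20.

3. Step 13. Under protic acid a freed phenol may add to the neighbouring prenyl double bond and form a 2,2-dimethylchroman. The fallback replaces acid solvolysis by an aprotic acetal-to-silyl-ether exchange; it sets out from 29 and comes back at 30. TMSOTf and 2,2'-bipyridyl in MeCN at 0 °C convert both aryl MOM ethers (and the free phenol) into trimethylsilyl ethers, giving the tris(trimethylsilyl) ether F12, which is not isolated and is hydrolysed with water at neutral pH to 30.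

**Further compounds**

F1 | step 11 | 2,4-bis(methoxymethoxy)-3-(3-methylbut-2-en-1-yl)benzaldehyde | CC(C)=CCc1c(OCOC)ccc(C=O)c1OCOC
F2 | step 11 | 2,4-dihydroxy-3-(3-methylbut-2-en-1-yl)benzaldehyde | CC(C)=CCc1c(O)ccc(C=O)c1O
F3 | step 11 | 2,4-bis(allyloxy)-3-(3-methylbut-2-en-1-yl)benzaldehyde | CC(C)=CCc1c(OCC=C)ccc(C=O)c1OCC=C
F4 | step 11 | [2,4-bis(allyloxy)-3-(3-methylbut-2-en-1-yl)phenyl]methanol | CC(C)=CCc1c(OCC=C)ccc(CO)c1OCC=C
F5 | step 11 | 1-(chloromethyl)-2,4-bis(allyloxy)-3-(3-methylbut-2-en-1-yl)benzene | CC(C)=CCc1c(OCC=C)ccc(CCl)c1OCC=C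
F6 | step 11 | (4S)-4-benzyl-3-[(2S)-2-Ar-3-[2,4-bis(allyloxy)-3-(3-methylbut-2-en-1-yl)phenyl]propanoyl]-1,3-oxazolidin-2-one | CC(C)=CCc1c(OCOC)ccc([C@H](Cc2ccc(OCC=C)c(CC=C(C)C)c2OCC=C)C(=O)N2C(=O)OC[C@@H]2Cc2ccccc2)c1OCOC
F7 | step 11 | (2S)-2-Ar-3-[2,4-bis(allyloxy)-3-(3-methylbut-2-en-1-yl)phenyl]propan-1-ol | CC(C)=CCc1c(OCOC)ccc([C@H](Cc2ccc(OCC=C)c(CC=C(C)C)c2OCC=C)CO)c1OCOC
F8 | step 9 | tert-butyl{[(2S)-2-Ar-pent-4-en-1-yl]oxy}dimethylsilane | CC(C)=CCc1c(OCOC)ccc([C@H](CC=C)CO[Si](C)(C)C(C)(C)C)c1OCOC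
F9 | step 9 | (4S)-4-Ar-5-[(tert-butyldimethylsilyl)oxy]pentan-1-ol | CC(C)=CCc1c(OCOC)ccc([C@H](CCCO)CO[Si](C)(C)C(C)(C)C)c1OCOC
F10 | step 9 | (4S)-4-Ar-5-[(tert-butyldimethylsilyl)oxy]pentanoic acid | CC(C)=CCc1c(OCOC)ccc([C@H](CCC(=O)O)CO[Si](C)(C)C(C)(C)C)c1OCOC
F11 | step 9 | (4S)-4-Ar-5-hydroxypentanoic acid | CC(C)=CCc1c(OCOC)ccc([C@H](CCC(=O)O)CO)c1OCOC
F12 | step 13 | tris(trimethylsilyl) ether of 30 | CC(C)=CCc1c(O[Si](C)(C)C)ccc([C@H]2COc3c(ccc(O[Si](C)(C)C)c3CC=C(C)C)C2)c1O[Si](C)(C)C
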